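**Conventions.** Oxolane: O1, C2 (4-oxygenated phenyl, next to C3), C3 (carries the benzofuranyl group), C4 (3,5-dioxygenated phenyl), C5 (4-oxygenated phenyl). Dihydrobenzofuran: O1', C2', C3', C3a', C4'–C7', C7a'; ring D is its benzo ring. Bn = benzyl. DBF = the (2R,3R)-6-(benzyloxy)-2-[4-(benzyloxy)phenyl]-3-[3,5-bis(benzyloxy)phenyl]-2,3-dihydro-1-benzofuran-4-yl group.

## Analysis of the target

The target (26) is a resveratrol trimer: a 2,3,4,5-tetraaryl oxolane joined through C3 to C4' of a trans-2,3-diaryl-2,3-dihydrobenzofuran, with eight free phenols on five benzene rings. It has six stereocentres, (2S,3S,4R,5S) in the oxolane and (2'R,3'R) in the dihydrobenzofuran. In the oxolane the aryl groups on C2, C3 and C4 lie on one face and the C5 aryl on the other; the two ring systems are related only across the C3–C4' single bond. The ring ether bonds O1–C2, O1–C5 and O1'–C2' are 4-hydroxybenzylic and ionise under protic or Lewis acids. Because the all-cis C2–C3–C4 array is the less stable arrangement, any such ionisation would epimerise it; the electron-rich rings are also easily oxidised or alkylated. The difficulty is to build three contiguous cis aryl-bearing carbons with no heteroatom handle, relate them to the remote C2'/C3' pair, and carry them to the end without equilibration. The strategy reads C3–C4 with their cis aryl groups as a Z-1,2-diarylethene, and C2 plus the future C5 as the two carbons of a monoaryl ketene. One [2+2] cycloaddition then makes C2–C3 and C4–C5, and the temporary C2–C5 bond of the cyclobutanone is later exchanged for O1.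

## Retrosynthetic reasoning

**26 to 25.** The eight phenols are masked as benzyl ethers and released last by hydrogenolysis. Methyl ethers would need a boron trihalide, which would ionise the benzylic ring ethers and scramble C2 and C5; benzyl ethers come off under neutral conditions.

**25 to 22 and 23.** The C5–aryl bond is cut. C5 is the only oxolane carbon whose aryl group is trans to its neighbour, so it is best introduced by a nucleophile adding to a C5 oxocarbenium ion on the face away from the three cis aryl groups. The forward reaction is displacement of the anomeric sulfone of 22 by the arylzinc 24 made from Grignard reagent 23.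

**22 to 21 to 20 to 19.** Sulfone 22 comes from lactol 21 and this from lactone 20. The O1–C2 bond of 20 is traced back to the C2–C5 bond of cyclobutanone 19: a Baeyer–Villiger reaction inserts oxygen with retention at the migrating carbon. Ring strain makes the step easy, and the 4-alkoxybenzylic C2 should migrate in preference to the 3,5-dialkoxybenzylic C4. The carbon ring thus serves only to set stereochemistry.

**19 to 15 and 18 (key disconnection).** C2–C3 and C4–C5 are cut together. This is the only pair of bonds whose simultaneous formation turns alkene geometry into the C3/C4 cis relationship and, through the known preference of ketene cycloadditions, places the C2 aryl on the same face. Ketene 18 is generated without base from diazoketone 17, so the epimerisable α-aryl ketone 19 never meets an amine. The forward reaction must control the orientation (carbonyl carbon to C4) and the alkene face.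

**15 to 14 to 11 and 13.** The Z-alkene comes from diarylalkyne 14 by semihydrogenation, and 14 from aryl bromide 11 and alkyne 13 by cross-coupling. The C4'–C(sp) bond is chosen because the bromine can be carried on ring D from the first step.

**11 to 10 to 9 to 8 to 7.** The C2'–C3' bond of the dihydrobenzofuran is cut. A chiral dirhodium carbene from diaryldiazomethane 9 inserts into the benzylic C–H bond of the ortho aryl benzyl ether, setting C3' under catalyst control. C2' is then equilibrated from cis (10) to trans (11). Diazo compound 9 comes from hydrazone 8 of ketone 7.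

**7 to 5 and 6; 5 to 4 to 3 to 1 and 2.** The ether O1'–CH2 is made by alkylating the chelated phenol of 5 with chloride 6. Ketone 5 comes from tetraphenol 4 by selective benzylation of the three unchelated phenols, 4 from 3 by demethylation, and 3 from 1 and 2 by acylation. The acylation places carbonyl, bromine and both oxygens of ring D correctly in one step.

**17 to 16; 13 to 12.** The diazoketone is the acylation product of acid chloride 16; the alkyne is the one-carbon homologue of aldehyde 12.

## Alternatives that were turned down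

**Alternative 1:** ring D built by a ruthenium-catalysed [2+2+2].
- Disconnection: the three ring D bonds C3a'–C7a', C4'–C5' and C6'–C7'. Ring D and the fused dihydrofuran would arise from a diyne tethered through O1'–C2'–C3' and a monoalkoxyacetylene.
- Forward key step: a cyclopentadienyl-ruthenium chloride catalyst joins the three alkynes to give A1, the target as its heptamethyl 6'-ethyl ether.
- For it: ring D is made with its substitution fixed by connectivity. This avoids the regioselective arene acylation, the hindered hydrazone and the hindered cross-coupling of the chosen route; on these points it is stronger.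
- Against it: all six stereocentres must already be present in the open-chain diyne, so the key step does nothing for the all-cis oxolane, which is the real problem. The ynol ether must be made on a 4-methoxybenzylic secondary alcohol, a fragile arrangement. The third alkyne can insert in two orientations. A1 needs a boron trihalide for deprotection, which the benzylic ring ethers are unlikely to survive.
- Comparison: the ketene cycloaddition creates three stereocentres and a ring in the step that carries the risk, and its protecting groups leave under neutral conditions.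

**Alternative 2:** copper-carbene [4+1] to a 2,3-dihydrofuran.
- Disconnection: O1–C5 and C4–C5, from a 1,2,3-triarylpropenone (C2, C3, C4 and O1) and an arylcarbene carbon (C5).
- Forward key step: a copper carbene with a chiral bisoxazoline is captured by the enone oxygen and the ylide closes to A2, the 4,5-trans tetraaryl 2,3-dihydrofuran. Hydrogenation of C2=C3 anti to the C4 aryl would then set C2 and C3.
- For it: three components are joined convergently, and C5 is set trans to C4 in the ring-forming step. This is stronger than the chosen route, which needs oxocarbenium chemistry on a sensitive lactol for the same centre.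
- Against it: a donor-only aryldiazomethane is hard to handle and can cyclopropanate or dimerise. The enone needs defined geometry. The hydrogenation of a tetrasubstituted, tetra-aryl enol ether shielded on both faces is slow and invites hydrogenolysis of the benzylic C–O bonds and aromatisation to the furan.
- Comparison: two of the three cis centres depend on that hydrogenation; in the chosen route the cis triad follows from alkene geometry in a bond-forming event.

**Alternative 3:** late ortho-quinone methide [4+1].
- Disconnection: C2'–C3' and O1'–C2', closed last on a ring D benzhydrol attached to the finished oxolane.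
- Forward key step: the ortho-quinone methide adds a benzylic sulfonium ylide at C3' and closes by displacement of the sulfide, giving A3, the octamethyl ether of the target, with the new ring trans.
- For it: the annulation is robust and trans-selective, and more dependable than the carbene insertion used here for the same ring.
- Against it: the quinone methide is planar, so the C3' configuration relative to the oxolane rests on substrate control through the C3–C4' bond. The disconnection gives no route to the enantiopure all-cis oxolane it presupposes. A3 again needs a boron trihalide.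
- Comparison: the chosen route sets C2'/C3' by catalyst control early and solves the oxolane in its key step. The price is that the cycloaddition must read the remote centres to choose the alkene face. The same annulation is kept, in racemic form, as the fallback for step 6.

Key step: step 12

Assumption: the carbene insertion of step 6 is taken to give the 2,3-cis isomer. Rh2(PTAD)4 is used as the enantiomer that delivers the (3R) configuration; if the trans isomer forms directly, step 7 is omitted.

## Route

Step 1
Reactants: 1 1-bromo-3,5-dimethoxybenzene; 2 3,5-dimethoxybenzoyl chloride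
Product: 3 (2-bromo-4,6-dimethoxyphenyl)(3,5-dimethoxyphenyl)methanone
Conditions: AlCl3, CH2Cl2, 0 to 25 °C
Reagents that add atoms: none
Why: Friedel–Crafts acylation; the acylium ion attacks 1 para to one methoxy group and ortho to the other rather than between the two methoxy groups, so bromine (future C4') and both oxygens (future C6' and O1') of ring D are placed in one step.

Step 2
Reactants: 3 (2-bromo-4,6-dimethoxyphenyl)(3,5-dimethoxyphenyl)methanone
Product: 4 (2-bromo-4,6-dihydroxyphenyl)(3,5-dihydroxyphenyl)methanone
Conditions: BBr3, CH2Cl2, −78 to 25 °C; MeOH, H2O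
Reagents that add atoms: none
Why: Lewis-acid cleavage of the four aryl methyl ethers; ketone and aryl bromide are inert and no acid-labile centre exists yet, so the change to benzyl protection is made at this robust stage.

Step 3
Reactants: 4 (2-bromo-4,6-dihydroxyphenyl)(3,5-dihydroxyphenyl)methanone
Product: 5 [4-(benzyloxy)-2-bromo-6-hydroxyphenyl][3,5-bis(benzyloxy)phenyl]methanone
Conditions: BnBr (3 equiv), K2CO3, acetone, 25 °C
Reagents that add atoms: benzyl bromide, BrCc1ccccc1
Why: Williamson etherification; the phenol ortho to the carbonyl is hydrogen-bonded to it and hindered, so with three equivalents of halide and a mild base the three other phenols should react first.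

Step 4
Reactants: 5 [4-(benzyloxy)-2-bromo-6-hydroxyphenyl][3,5-bis(benzyloxy)phenyl]methanone; 6 1-(benzyloxy)-4-(chloromethyl)benzene
Product: 7 [4-(benzyloxy)-2-{[4-(benzyloxy)phenyl]methoxy}-6-bromophenyl][3,5-bis(benzyloxy)phenyl]methanone
Conditions: Cs2CO3, n-Bu4NI (cat.), DMF, 60 °C
Reagents that add atoms: none
Why: Williamson etherification of the remaining chelated phenol under more forcing conditions; it puts the CH2 group that becomes C2', with its 4-(benzyloxy)phenyl group, on the future O1'.

Step 5
Reactants: 7 [4-(benzyloxy)-2-{[4-(benzyloxy)phenyl]methoxy}-6-bromophenyl][3,5-bis(benzyloxy)phenyl]methanone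
Product: 8 the hydrazone of ketone 7 (C=N–NH2 in place of C=O, either geometry)
Conditions: N2H4·H2O (excess), AcOH (cat.), n-BuOH, 110 °C
Reagents that add atoms: hydrazine, NN
Why: Hydrazone condensation; the doubly ortho-substituted diaryl ketone needs excess hydrazine and heat, which benzyl ethers and the aryl bromide tolerate.

Step 6
Reactants: 8 the hydrazone of ketone 7
Product: 10 (2S,3R)-6-(benzyloxy)-2-[4-(benzyloxy)phenyl]-3-[3,5-bis(benzyloxy)phenyl]-4-bromo-2,3-dihydro-1-benzofuran (2,3-cis), via diaryldiazomethane 9 (not isolated)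
Conditions: MnO2, CH2Cl2, 0 °C, filter; Rh2(PTAD)4 (1 mol %; ligand enantiomer chosen for the 3R product), CH2Cl2, −20 to 0 °C
Reagents that add atoms: none
Why: Oxidation of the hydrazone gives the diazo compound, whose dirhodium carbene inserts into the benzylic C–H bond of the ortho aryl benzyl ether (1,5-insertion) and closes the dihydrofuran ring; the chiral carboxylate ligands set C3', and the cis isomer is the expected kinetic product for donor/donor carbenes of this class.

Step 7
Reactants: 10 the (2S,3R)-cis 4-bromodihydrobenzofuran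
Product: 11 (2R,3R)-6-(benzyloxy)-2-[4-(benzyloxy)phenyl]-3-[3,5-bis(benzyloxy)phenyl]-4-bromo-2,3-dihydro-1-benzofuran (2,3-trans)
Conditions: CF3CO2H, CH2Cl2, −20 to 0 °C
Reagents that add atoms: none
Why: Acid-mediated epimerisation; reversible ionisation of the O1'–C2' bond to a 4-alkoxybenzylic cation and reclosure by the phenol gives the more stable trans isomer, while C3' is not touched and keeps the catalyst-derived configuration.

Step 8
Reactants: 12 3,5-bis(benzyloxy)benzaldehyde
Product: 13 1,3-bis(benzyloxy)-5-ethynylbenzene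
Conditions: dimethyl (1-diazo-2-oxopropyl)phosphonate, K2CO3, MeOH/THF, 0 to 25 °C
Reagents that add atoms: dimethyl (1-diazo-2-oxopropyl)phosphonate, COP(=O)(OC)C(=[N+]=[N-])C(C)=O
Why: Seyferth–Gilbert homologation with the Ohira–Bestmann reagent; a non-enolisable aryl aldehyde is converted cleanly into the terminal alkyne under mild base.

Step 9
Reactants: 11 the (2R,3R)-trans 4-bromodihydrobenzofuran; 13 1,3-bis(benzyloxy)-5-ethynylbenzene
Product: 14 1,3-bis(benzyloxy)-5-(DBF-ethynyl)benzene, i.e. DBF–C≡C–C6H3(OBn)2-3,5
Conditions: PdCl2(MeCN)2 (cat.), XPhos, Cs2CO3, MeCN, 80 °C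
Reagents that add atoms: none
Why: Copper-free Sonogashira coupling; a bulky electron-rich phosphine lets zerovalent palladium insert into the hindered, electron-rich aryl bromide, and the stereocentres are remote from any basic site.

Step 10
Reactants: 14 the diarylalkyne DBF–C≡C–C6H3(OBn)2-3,5
Product: 15 1,3-bis(benzyloxy)-5-[(Z)-2-DBF-ethenyl]benzene
Conditions: H2 (1 atm), Pd/CaCO3–Pb(OAc)2, quinoline, EtOAc, 25 °C
Reagents that add atoms: none
Why: Lindlar semihydrogenation; syn delivery of hydrogen on the poisoned surface gives the Z-alkene, and benzyl ethers and the ring ether are not cleaved by this catalyst.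

Step 11
Reactants: 16 4-(benzyloxy)benzoyl chloride
Product: 17 1-[4-(benzyloxy)phenyl]-2-diazoethan-1-one
Conditions: Me3SiCHN2, MeCN/THF, 0 to 25 °C
Reagents that add atoms: (trimethylsilyl)diazomethane, C[Si](C)(C)C=[N+]=[N-]
Why: Acylation of a diazoalkane (Arndt–Eistert-type diazoketone synthesis); chloride removes the silyl group from the acylated intermediate to give the diazoketone.

Step 12
Reactants: 15 1,3-bis(benzyloxy)-5-[(Z)-2-DBF-ethenyl]benzene; 17 1-[4-(benzyloxy)phenyl]-2-diazoethan-1-one
Product: 19 (2S,3S,4R)-2-[4-(benzyloxy)phenyl]-4-[3,5-bis(benzyloxy)phenyl]-3-DBF-cyclobutan-1-one (the three ring substituents cis), via [4-(benzyloxy)phenyl]ketene 18 (not isolated)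
Conditions: hν (450 nm LEDs), PhMe, 40 °C; 17 (4 equiv) added slowly to 15 (0.5 M)
Reagents that add atoms: none
Why: Proposed new method: visible light, absorbed only by the diazoketone and not by the stilbene (so Z/E isomerisation and electrocyclisation of 15 are avoided), expels N2 with 1,2-shift of the aryl group (Wolff rearrangement) to give ketene 18 without base; the ketene then adds to the alkene in an asynchronous concerted [2+2] in which its carbonyl carbon bonds first to C4 and the C2–C3 bond then closes the four-membered ring. The closest known reaction type is the thermal or Lewis-acid-promoted ketene–alkene [2+2] cycloaddition, and the untested element is a photogenerated monoaryl ketene meeting a hindered, electron-neutral Z-1,2-diarylethene. The ring is closed by cycloaddition, suprafacially on the alkene, so the Z geometry becomes the C3/C4 cis relationship. C2 is set by the usual ketene preference: the ketene approaches with its hydrogen toward the alkene substituents and the closing rotation carries the aryl group onto their face, giving the all-cis ketone. Regiochemistry should follow from the less hindered C4 bonding to the sp carbon while the developing positive charge at C3 is stabilised by the more electron-rich, ortho-alkylated ring D. The face is chosen by the C3' aryl group: in the rotamer with the vinylic C3–H beside the C3' hydrogen and the styryl arm over C5', that aryl covers one alkene face and attack on the other gives the (3S) configuration required. Slow generation keeps the ketene concentration low so that cycloaddition can compete with dimerisation, and the absence of amine protects the two α-aryl centres of the product.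

Step 13
Reactants: 19 the all-cis triarylcyclobutanone
Product: 20 (3R,4S,5S)-5-[4-(benzyloxy)phenyl]-3-[3,5-bis(benzyloxy)phenyl]-4-DBF-oxolan-2-one (lactone C5, C4 and C3 are C2, C3 and C4 of the target)
Conditions: mCPBA, NaHCO3, CH2Cl2, 0 °C
Reagents that add atoms: 3-chloroperbenzoic acid, O=C(OO)c1cccc(Cl)c1
Why: Baeyer–Villiger oxidation driven by ring strain; in the Criegee intermediate the 4-alkoxybenzylic C2 migrates in preference to the 3,5-dialkoxybenzylic C4 (the meta oxygens are inductively withdrawing) and does so with retention, so O1 enters between C5 and C2 and the cis triad is kept; the buffer prevents acid-promoted epimerisation.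

Step 14
Reactants: 20 the all-cis triaryl lactone
Product: 21 (2S,3S,4R)-2-[4-(benzyloxy)phenyl]-4-[3,5-bis(benzyloxy)phenyl]-3-DBF-oxolan-5-ol (target numbering, both C5 epimers)
Conditions: i-Bu2AlH, PhMe/CH2Cl2, −78 °C; aq. potassium sodium tartrate
Reagents that add atoms: none
Why: Partial hydride reduction of a lactone; the tetrahedral aluminium hemiacetal is stable at −78 °C and gives the lactol on neutral work-up, and the crude lactol is used at once because its open hydroxy-aldehyde form could enolise at C4.

Step 15
Reactants: 21 the lactol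
Product: 22 (2S,3S,4R)-2-[4-(benzyloxy)phenyl]-4-[3,5-bis(benzyloxy)phenyl]-3-DBF-5-(phenylsulfonyl)oxolane (both C5 epimers)
Conditions: PhSO2H, CaCl2, CH2Cl2, 0 to 25 °C
Reagents that add atoms: benzenesulfinic acid, O=S(O)c1ccccc1
Why: Anomeric sulfone formation; the mildly acidic sulfinic acid ionises the lactol and sulfinate captures the oxocarbenium ion at sulfur, giving a stable precursor that re-ionises under mild Lewis acids; the C5 configuration is irrelevant because it is lost again in the next step.

Step 16
Reactants: 22 the anomeric sulfone; 23 [4-(benzyloxy)phenyl]magnesium bromide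
Product: 25 (2S,3S,4R,5S)-2,5-bis[4-(benzyloxy)phenyl]-4-[3,5-bis(benzyloxy)phenyl]-3-DBF-oxolane (octabenzyl ether of the target), via bis[4-(benzyloxy)phenyl]zinc 24 (not isolated)
Conditions: 23, ZnBr2, THF, 0 °C; then 22, 25 °C
Reagents that add atoms: zinc bromide, [Zn+2].[Br-].[Br-] (zinc of intermediate 24 only)
Why: Substitution of an anomeric sulfone by an arylzinc reagent, a known route to trans-2,5-diaryl oxolanes; the zinc and magnesium halides assist loss of sulfinate and the aryl group adds to the planar C5 oxocarbenium ion on the face away from the three cis aryl groups on C2, C3 and C4, which makes the C5 aryl trans to the C4 aryl.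

Step 17
Reactants: 25 the octabenzyl ether
Product: 26 5-{(2R,3R)-6-hydroxy-2-(4-hydroxyphenyl)-4-[(2S,3S,4R,5S)-4-(3,5-dihydroxyphenyl)-2,5-bis(4-hydroxyphenyl)oxolan-3-yl]-2,3-dihydro-1-benzofuran-3-yl}benzene-1,3-diol (CNP0202577.3)
Conditions: H2 (1 atm), Pd/C, EtOAc/MeOH, 25 °C
Reagents that add atoms: none
Why: Hydrogenolysis of eight aryl benzyl ethers under neutral conditions; O-benzyl cleavage is much faster than hydrogenolysis of the hindered secondary ring C–O bonds, and without acid no stereocentre can ionise, so the reaction is stopped once the last benzyl group has gone.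

## Compound list

1 | 1-bromo-3,5-dimethoxybenzene | COc1cc(Br)cc(OC)c1 | starting material
2 | 3,5-dimethoxybenzoyl chloride | COc1cc(OC)cc(C(=O)Cl)c1 | starting material
3 | (2-bromo-4,6-dimethoxyphenyl)(3,5-dimethoxyphenyl)methanone | COc1cc(OC)cc(C(=O)c2c(Br)cc(OC)cc2OC)c1 | intermediate
4 | (2-bromo-4,6-dihydroxyphenyl)(3,5-dihydroxyphenyl)methanone | Oc1cc(O)cc(C(=O)c2c(Br)cc(O)cc2O)c1 | intermediate
5 | [4-(benzyloxy)-2-bromo-6-hydroxyphenyl][3,5-bis(benzyloxy)phenyl]methanone | O=C(c1cc(OCc2ccccc2)cc(OCc2ccccc2)c1)c1c(O)cc(OCc2ccccc2)cc1Br | intermediate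
6 | 1-(benzyloxy)-4-(chloromethyl)benzene | ClCc1ccc(OCc2ccccc2)cc1 | starting material
7 | [4-(benzyloxy)-2-{[4-(benzyloxy)phenyl]methoxy}-6-bromophenyl][3,5-bis(benzyloxy)phenyl]methanone | O=C(c1cc(OCc2ccccc2)cc(OCc2ccccc2)c1)c1c(OCc2ccc(OCc3ccccc3)cc2)cc(OCc2ccccc2)cc1Br | intermediate
8 | hydrazone of ketone 7 | NN=C(c1cc(OCc2ccccc2)cc(OCc2ccccc2)c1)c1c(OCc2ccc(OCc3ccccc3)cc2)cc(OCc2ccccc2)cc1Br | intermediate
9 | diaryldiazomethane from 8 (C=N2 in place of C=N–NH2) | [N-]=[N+]=C(c1cc(OCc2ccccc2)cc(OCc2ccccc2)c1)c1c(OCc2ccc(OCc3ccccc3)cc2)cc(OCc2ccccc2)cc1Br | intermediate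
10 | (2S,3R)-6-(benzyloxy)-2-[4-(benzyloxy)phenyl]-3-[3,5-bis(benzyloxy)phenyl]-4-bromo-2,3-dihydro-1-benzofuran | Brc1cc(OCc3ccccc3)cc2c1[C@@H](c1cc(OCc3ccccc3)cc(OCc3ccccc3)c1)[C@@H](c1ccc(OCc3ccccc3)cc1)O2 | intermediate
11 | (2R,3R)-6-(benzyloxy)-2-[4-(benzyloxy)phenyl]-3-[3,5-bis(benzyloxy)phenyl]-4-bromo-2,3-dihydro-1-benzofuran | Brc1cc(OCc3ccccc3)cc2c1[C@@H](c1cc(OCc3ccccc3)cc(OCc3ccccc3)c1)[C@H](c1ccc(OCc3ccccc3)cc1)O2 | intermediate
12 | 3,5-bis(benzyloxy)benzaldehyde | O=Cc1cc(OCc2ccccc2)cc(OCc2ccccc2)c1 | starting material
13 | 1,3-bis(benzyloxy)-5-ethynylbenzene | C#Cc1cc(OCc2ccccc2)cc(OCc2ccccc2)c1 | intermediate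
14 | 1,3-bis(benzyloxy)-5-(DBF-ethynyl)benzene | C(#Cc1cc(OCc2ccccc2)cc(OCc2ccccc2)c1)c1cc(OCc3ccccc3)cc2c1[C@@H](c1cc(OCc3ccccc3)cc(OCc3ccccc3)c1)[C@H](c1ccc(OCc3ccccc3)cc1)O2 | intermediate
15 | 1,3-bis(benzyloxy)-5-[(Z)-2-DBF-ethenyl]benzene | c1ccccc1COc1cc(/C=C\c2cc(OCc4ccccc4)cc3c2[C@@H](c2cc(OCc4ccccc4)cc(OCc4ccccc4)c2)[C@H](c2ccc(OCc4ccccc4)cc2)O3)cc(OCc2ccccc2)c1 | intermediate
16 | 4-(benzyloxy)benzoyl chloride | O=C(Cl)c1ccc(OCc2ccccc2)cc1 | starting material
17 | 1-[4-(benzyloxy)phenyl]-2-diazoethan-1-one | [N-]=[N+]=CC(=O)c1ccc(OCc2ccccc2)cc1 | intermediate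
18 | [4-(benzyloxy)phenyl]ketene | O=C=Cc1ccc(OCc2ccccc2)cc1 | intermediate
19 | (2S,3S,4R)-2-[4-(benzyloxy)phenyl]-4-[3,5-bis(benzyloxy)phenyl]-3-DBF-cyclobutan-1-one | c1ccccc1COc1ccc([C@H]2C(=O)[C@@H](c3cc(OCc4ccccc4)cc(OCc4ccccc4)c3)[C@H]2c2cc(OCc4ccccc4)cc3c2[C@@H](c2cc(OCc4ccccc4)cc(OCc4ccccc4)c2)[C@H](c2ccc(OCc4ccccc4)cc2)O3)cc1 | intermediate
20 | (3R,4S,5S)-5-[4-(benzyloxy)phenyl]-3-[3,5-bis(benzyloxy)phenyl]-4-DBF-oxolan-2-one | c1ccccc1COc1ccc([C@H]2OC(=O)[C@@H](c3cc(OCc4ccccc4)cc(OCc4ccccc4)c3)[C@H]2c2cc(OCc4ccccc4)cc3c2[C@@H](c2cc(OCc4ccccc4)cc(OCc4ccccc4)c2)[C@H](c2ccc(OCc4ccccc4)cc2)O3)cc1 | intermediate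
21 | (2S,3S,4R)-2-[4-(benzyloxy)phenyl]-4-[3,5-bis(benzyloxy)phenyl]-3-DBF-oxolan-5-ol, both C5 epimers | c1ccccc1COc1ccc([C@H]2OC(O)[C@@H](c3cc(OCc4ccccc4)cc(OCc4ccccc4)c3)[C@H]2c2cc(OCc4ccccc4)cc3c2[C@@H](c2cc(OCc4ccccc4)cc(OCc4ccccc4)c2)[C@H](c2ccc(OCc4ccccc4)cc2)O3)cc1 | intermediate
22 | (2S,3S,4R)-2-[4-(benzyloxy)phenyl]-4-[3,5-bis(benzyloxy)phenyl]-3-DBF-5-(phenylsulfonyl)oxolane, both C5 epimers | c1ccccc1COc1ccc([C@H]2OC(S(=O)(=O)c3ccccc3)[C@@H](c3cc(OCc4ccccc4)cc(OCc4ccccc4)c3)[C@H]2c2cc(OCc4ccccc4)cc3c2[C@@H](c2cc(OCc4ccccc4)cc(OCc4ccccc4)c2)[C@H](c2ccc(OCc4ccccc4)cc2)O3)cc1 | intermediate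
23 | [4-(benzyloxy)phenyl]magnesium bromide | Br[Mg]c1ccc(OCc2ccccc2)cc1 | starting material
24 | bis[4-(benzyloxy)phenyl]zinc | c1ccccc1COc1ccc([Zn]c2ccc(OCc3ccccc3)cc2)cc1 | intermediate
25 | (2S,3S,4R,5S)-2,5-bis[4-(benzyloxy)phenyl]-4-[3,5-bis(benzyloxy)phenyl]-3-DBF-oxolane | c1ccccc1COc1ccc([C@H]2O[C@H](c3ccc(OCc4ccccc4)cc3)[C@@H](c3cc(OCc4ccccc4)cc(OCc4ccccc4)c3)[C@H]2c2cc(OCc4ccccc4)cc3c2[C@@H](c2cc(OCc4ccccc4)cc(OCc4ccccc4)c2)[C@H](c2ccc(OCc4ccccc4)cc2)O3)cc1 | intermediate
26 | 5-{(2R,3R)-6-hydroxy-2-(4-hydroxyphenyl)-4-[(2S,3S,4R,5S)-4-(3,5-dihydroxyphenyl)-2,5-bis(4-hydroxyphenyl)oxolan-3-yl]-2,3-dihydro-1-benzofuran-3-yl}benzene-1,3-diol | Oc1ccc([C@H]2O[C@H](c3ccc(O)cc3)[C@@H](c3cc(O)cc(O)c3)[C@H]2c2cc(O)cc3c2[C@@H](c2cc(O)cc(O)c2)[C@H](c2ccc(O)cc2)O3)cc1 | target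

## Step count and least certain steps

Total: 17 steps. Longest linear sequence: 15 steps (1–7, 9, 10, 12–17); steps 8 and 11 are side branches.

**Step 12 (key step, proposed new method).** Four processes can defeat it.
- Dimerisation of the ketene, or its capture by unreacted diazoketone, may outrun cycloaddition to a twisted, electron-neutral Z-stilbene.
- Bonding may occur in the opposite orientation, because the two alkene carbons differ little electronically.
- Attack may occur on the other alkene face, since facial control rests on a rotamer preference about C3–C4'.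
- The α-aryl centres of the strained ketone may epimerise on handling.

Lewis-acid promotion (EtAlCl2) would raise the rate but can change the endo/exo preference of aryl ketenes, so it is not relied on.

Fallback, known chemistry, from bromide 11 to lactone 20:
- Bromine–lithium exchange on 11 (n-BuLi, THF, −78 °C) and acylation with N-methoxy-N-methyl-2-[4-(benzyloxy)phenyl]acetamide F1 (from the commercial arylacetic acid) give the aryl benzyl ketone F2.
- Its potassium enolate (KN(SiMe3)2) is hydroxylated with a Davis oxaziridine to the α-hydroxy ketone F3.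
- F3 is esterified with commercial [3,5-bis(benzyloxy)phenyl]acetic acid (carbodiimide, DMAP) to the ester F4.
- DBU closes F4 by intramolecular Knoevenagel-type condensation to the 3,4,5-triaryl butenolide F5.
- cis-Hydrogenation of the tetrasubstituted alkene (H2, Rh/Al2O3, EtOAc, pressure) from the face opposite the C2 aryl gives the all-cis lactone 20.

This places every carbon and the ring oxygen by construction, so it also answers an unselective oxygen insertion in step 13. Its price is that C2 is formed without control relative to the dihydrobenzofuran: the two all-cis lactones must be separated, and the unwanted butenolide epimer can be re-equilibrated with base.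

**Step 6 (with its feeder step 5 and follow-up step 7).** Condensation of the doubly ortho-substituted ketone with hydrazine may stall. The ortho bromine may lower the enantio- or diastereoselectivity of insertion. The acid epimerisation may erode enantiopurity through elimination to a triarylethene and re-addition.

Fallback from ketone 5 to bromide 11:
- NaBH4 reduces 5 to the benzhydrol F6.
- 4-Methylbenzenesulfinic acid converts F6 into the sulfone F7, a base-labile ortho-quinone methide precursor.
- F7 reacts with 1-[4-(benzyloxy)benzyl]tetrahydrothiophenium chloride F8 (from chloride 6 and tetrahydrothiophene) and Cs2CO3 in a [4+1] annulation to the racemic trans-4-bromodihydrobenzofuran F9.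
- Preparative chromatography on a chiral stationary phase gives 11.

**Step 14.** The lactol may epimerise at C4 through enolisation of its ring-opened γ-hydroxy aldehyde, which would relieve the all-cis strain. Fallback from lactone 20 to sulfone 22: reduction with i-Bu2AlH at −78 °C and trapping of the aluminium hemiacetal in the same flask with Ac2O, pyridine and DMAP gives the lactol acetate F10, so the free lactol is never formed; F10 with PhSO2H and CaCl2 gives 22.

**Step 16.** The C5 oxocarbenium ion may lose the C4 proton to give an enol ether, or be captured by C5' of ring D in a Friedel–Crafts ring closure, faster than the aryl group is transferred. Fallback from lactol 21 to 25 that avoids a free cation: Me3SiBr converts 21 into the anomeric bromide F11, which is coupled without isolation with Grignard reagent 23 under Co(acac)3/TMEDA catalysis. The coupling runs through the C5 radical, which should again be arylated on the open face.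

## Further compounds

F1 | step 12 | N-methoxy-N-methyl-2-[4-(benzyloxy)phenyl]acetamide | CON(C)C(=O)Cc1ccc(OCc2ccccc2)cc1
F2 | step 12 | 2-[4-(benzyloxy)phenyl]-1-DBF-ethan-1-one | O=C(Cc1ccc(OCc2ccccc2)cc1)c1cc(OCc3ccccc3)cc2c1[C@@H](c1cc(OCc3ccccc3)cc(OCc3ccccc3)c1)[C@H](c1ccc(OCc3ccccc3)cc1)O2
F3 | step 12 | 2-[4-(benzyloxy)phenyl]-2-hydroxy-1-DBF-ethan-1-one, both carbinol epimers | O=C(C(O)c1ccc(OCc2ccccc2)cc1)c1cc(OCc3ccccc3)cc2c1[C@@H](c1cc(OCc3ccccc3)cc(OCc3ccccc3)c1)[C@H](c1ccc(OCc3ccccc3)cc1)O2
F4 | step 12 | 1-[4-(benzyloxy)phenyl]-2-oxo-2-DBF-ethyl [3,5-bis(benzyloxy)phenyl]acetate, both epimers | O=C(C(OC(=O)Cc1cc(OCc2ccccc2)cc(OCc2ccccc2)c1)c1ccc(OCc2ccccc2)cc1)c1cc(OCc3ccccc3)cc2c1[C@@H](c1cc(OCc3ccccc3)cc(OCc3ccccc3)c1)[C@H](c1ccc(OCc3ccccc3)cc1)O2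
F5 | step 12 | 5-[4-(benzyloxy)phenyl]-3-[3,5-bis(benzyloxy)phenyl]-4-DBF-furan-2(5H)-one, both C5 epimers | O=C1OC(c2ccc(OCc3ccccc3)cc2)C(c2cc(OCc3ccccc3)cc3c2[C@@H](c2cc(OCc4ccccc4)cc(OCc4ccccc4)c2)[C@H](c2ccc(OCc4ccccc4)cc2)O3)=C1c1cc(OCc2ccccc2)cc(OCc2ccccc2)c1
F6 | step 6 | [4-(benzyloxy)-2-bromo-6-hydroxyphenyl][3,5-bis(benzyloxy)phenyl]methanol, racemic | OC(c1cc(OCc2ccccc2)cc(OCc2ccccc2)c1)c1c(O)cc(OCc2ccccc2)cc1Br
F7 | step 6 | 5-(benzyloxy)-2-{[3,5-bis(benzyloxy)phenyl](4-methylbenzenesulfonyl)methyl}-3-bromophenol, racemic | Cc1ccc(S(=O)(=O)C(c2cc(OCc3ccccc3)cc(OCc3ccccc3)c2)c2c(O)cc(OCc3ccccc3)cc2Br)cc1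
F8 | step 6 | 1-[4-(benzyloxy)benzyl]tetrahydrothiophenium chloride | [Cl-].c1ccccc1COc1ccc(C[S+]2CCCC2)cc1
F9 | step 6 | racemic trans-6-(benzyloxy)-2-[4-(benzyloxy)phenyl]-3-[3,5-bis(benzyloxy)phenyl]-4-bromo-2,3-dihydro-1-benzofuran (one enantiomer drawn) | Brc1cc(OCc3ccccc3)cc2c1[C@@H](c1cc(OCc3ccccc3)cc(OCc3ccccc3)c1)[C@H](c1ccc(OCc3ccccc3)cc1)O2
F10 | step 14 | (2S,3S,4R)-2-[4-(benzyloxy)phenyl]-4-[3,5-bis(benzyloxy)phenyl]-3-DBF-oxolan-5-yl acetate, both C5 epimers | c1ccccc1COc1ccc([C@H]2OC(OC(C)=O)[C@@H](c3cc(OCc4ccccc4)cc(OCc4ccccc4)c3)[C@H]2c2cc(OCc4ccccc4)cc3c2[C@@H](c2cc(OCc4ccccc4)cc(OCc4ccccc4)c2)[C@H](c2ccc(OCc4ccccc4)cc2)O3)cc1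
F11 | step 16 | (2S,3S,4R)-2-[4-(benzyloxy)phenyl]-4-[3,5-bis(benzyloxy)phenyl]-5-bromo-3-DBF-oxolane, both C5 epimers | c1ccccc1COc1ccc([C@H]2OC(Br)[C@@H](c3cc(OCc4ccccc4)cc(OCc4ccccc4)c3)[C@H]2c2cc(OCc4ccccc4)cc3c2[C@@H](c2cc(OCc4ccccc4)cc(OCc4ccccc4)c2)[C@H](c2ccc(OCc4ccccc4)cc2)O3)cc1
A1 | alternative 1 | heptamethyl 6'-ethyl ether of the target | COc1ccc([C@H]2O[C@H](c3ccc(OC)cc3)[C@@H](c3cc(OC)cc(OC)c3)[C@H]2c2cc(OCC)cc3c2[C@@H](c2cc(OC)cc(OC)c2)[C@H](c2ccc(OC)cc2)O3)cc1
A2 | alternative 2 | 4,5-trans tetraaryl 2,3-dihydrofuran (methyl ethers) | COc1ccc(C2=C(c3cc(OC)cc4c3[C@@H](c3cc(OC)cc(OC)c3)[C@H](c3ccc(OC)cc3)O4)[C@H](c3cc(OC)cc(OC)c3)[C@@H](c3ccc(OC)cc3)O2)cc1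
A3 | alternative 3 | octamethyl ether of the target | COc1ccc([C@H]2O[C@H](c3ccc(OC)cc3)[C@@H](c3cc(OC)cc(OC)c3)[C@H]2c2cc(OC)cc3c2[C@@H](c2cc(OC)cc(OC)c2)[C@H](c2ccc(OC)cc2)O3)cc1
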